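**Retrosynthetic overview**
- Cyclopropane (last ring): palladium-carbene CH2 transfer to the cis-disubstituted olefin of a butenolide-fused cycloocta-1,3-diene, anti to the allylic methyl group.
- Butenolide and eight-membered ring (one operation): ring-expanding enyne metathesis of a cyclohexenylmethyl propiolate; the ring C=C of a six-membered template is cut and the two alkyne carbons are spliced in.
- Cyclohexene template: from a cis-fused γ-lactone (convex-face alkylation sets the side-chain centre; reduction; primary acetate).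
- Lactone: from (S)-5-methylcyclohexenone by trans-epoxidation, enol triflation, Stille hydroxymethylation/palladium syn-1,4-acetoxylation and Ireland–Claisen 1,3-chirality transfer.
- Ring order: cyclohexene (template, later expanded) → γ-lactone (auxiliary, later opened) → butenolide + cyclooctadiene together → cyclopropane.

Assumption: the target is the single stereoisomer encoded by the given SMILES; all descriptors in the names below were derived from that SMILES.

**Route**

Step 1
Reactants: 1 (E)-but-2-enal (crotonaldehyde); 2 tert-butyl 3-oxobutanoate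
Product: 4 (5S)-5-methylcyclohex-2-en-1-one, via Michael adduct 3 (not isolated)
Conditions: (R)-2-{bis[3,5-bis(trifluoromethyl)phenyl](trimethylsilyloxy)methyl}pyrrolidine (10 mol %), toluene, rt; then TsOH·H2O, 80 °C
Reagents that add atoms: none
Why: Iminium-catalysed Michael addition of the β-keto ester to the enal face left open by the diarylprolinol silyl ether sets the methyl-bearing carbon as S, and acid then drives intramolecular aldol condensation, tert-butyl ester cleavage and decarboxylation (organocatalytic Michael/aldol annulation).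

Step 2
Reactants: 4 (5S)-5-methylcyclohex-2-en-1-one
Product: 5 (1S,4S,6S)-4-methyl-7-oxabicyclo[4.1.0]heptan-2-one
Conditions: 30 % H2O2, NaOH (cat.), MeOH, 0 °C
Reagents that add atoms: hydrogen peroxide, OO
Why: Weitz–Scheffer nucleophilic epoxidation, in which hydroperoxide adds axially to the β-carbon anti to the ring methyl group, so the oxirane is trans to the methyl and the later carbinol centre is fixed here.

Step 3
Reactants: 5 (1S,4S,6S)-4-methyl-7-oxabicyclo[4.1.0]heptan-2-one
Product: 6 (1S,4S,6S)-4-methyl-7-oxabicyclo[4.1.0]hept-2-en-2-yl trifluoromethanesulfonate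
Conditions: LiN(iPr)2, THF, −78 °C; then PhNTf2, −78 to 0 °C
Reagents that add atoms: N-phenylbis(trifluoromethanesulfonimide), O=S(=O)(N(c1ccccc1)S(=O)(=O)C(F)(F)F)C(F)(F)F
Why: Kinetic deprotonation can only take place at the ring CH2 next to the carbonyl (the other α-carbon is the oxirane CH), and O-sulfonylation of the lithium enolate gives the enol triflate (enolate triflation).

Step 4
Reactants: 6 (1S,4S,6S)-4-methyl-7-oxabicyclo[4.1.0]hept-2-en-2-yl trifluoromethanesulfonate
Product: 8 (1R,4S,6S)-4-hydroxy-2-(hydroxymethyl)-6-methylcyclohex-2-en-1-yl acetate, via vinyl oxirane 7 (not isolated)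
Conditions: Bu3SnCH2OH, Pd(PPh3)4 (5 mol %), LiCl, AcOH (2 equiv), dioxane, 60 °C
Reagents that add atoms: (tributylstannyl)methanol, CCCC[Sn](CCCC)(CCCC)CO; acetic acid, CC(=O)O
Why: Stille hydroxymethylation of the enol triflate gives vinyl oxirane 7, which the same zerovalent palladium ionises with inversion, and acetate then attacks the distal allyl terminus anti to palladium, that is syn to the oxirane oxygen and anti to the methyl group (Tsuji–Trost syn-1,4-acyloxylation), setting the acetoxy carbon as R.

Step 5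
Reactants: 8 (1R,4S,6S)-4-hydroxy-2-(hydroxymethyl)-6-methylcyclohex-2-en-1-yl acetate
Product: 11 (3aR,6S,7aS)-4-(hydroxymethyl)-6-methyl-3a,6,7,7a-tetrahydro-1-benzofuran-2(3H)-one, via silyl ketene acetal 9 (not isolated), via hydroxy acid 10 (not isolated)
Conditions: Me3SiCl (5 equiv), then LiN(iPr)2 (3.3 equiv), THF, −78 to 65 °C; then 1 M HCl, rt
Reagents that add atoms: none
Why: Ireland–Claisen rearrangement of the silyl ketene acetal moves the chirality suprafacially from the acetoxy carbon to the ring carbon next to the carbinol, so the new C–C bond is cis to the hydroxyl and acid work-up closes the cis-fused γ-lactone (the acetoxy stereocentre is consumed).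

Step 6
Reactants: 11 (3aR,6S,7aS)-4-(hydroxymethyl)-6-methyl-3a,6,7,7a-tetrahydro-1-benzofuran-2(3H)-one
Product: 13 (3S,3aR,6S,7aS)-4-{[(tert-butyldimethylsilyl)oxy]methyl}-6-methyl-3-(4-methylpent-3-en-1-yl)-3a,6,7,7a-tetrahydro-1-benzofuran-2(3H)-one, via C3-alkylated hydroxy lactone 12 (not isolated)
Conditions: LiN(iPr)2 (2.2 equiv), THF–HMPA, −78 °C; 5-bromo-2-methylpent-2-ene, −78 to −20 °C; then tBuMe2SiCl, 0 °C
Reagents that add atoms: 5-bromo-2-methylpent-2-ene, CC(C)=CCCBr; tert-butyldimethylsilyl chloride, CC(C)(C)[Si](C)(C)Cl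
Why: The lithium enolate of the cis-fused bicyclic lactone is alkylated on its convex face, anti to the cyclohexene ring, which sets the side-chain centre as S, and the remaining lithium alkoxide is silylated in the same flask (diastereoselective lactone enolate alkylation).

Step 7
Reactants: 13 (3S,3aR,6S,7aS)-4-{[(tert-butyldimethylsilyl)oxy]methyl}-6-methyl-3-(4-methylpent-3-en-1-yl)-3a,6,7,7a-tetrahydro-1-benzofuran-2(3H)-one
Product: 14 (1S,2R,5S)-3-{[(tert-butyldimethylsilyl)oxy]methyl}-2-[(2S)-1-hydroxy-6-methylhept-5-en-2-yl]-5-methylcyclohex-3-en-1-ol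
Conditions: LiAlH4, THF, 0 °C
Reagents that add atoms: none
Why: Hydride reduction of the lactone gives the primary/secondary diol without touching the silyl ether or the olefins, and no stereocentre changes.

Step 8
Reactants: 14 (1S,2R,5S)-3-{[(tert-butyldimethylsilyl)oxy]methyl}-2-[(2S)-1-hydroxy-6-methylhept-5-en-2-yl]-5-methylcyclohex-3-en-1-ol
Product: 15 (2S)-2-[(1R,4S,6S)-2-{[(tert-butyldimethylsilyl)oxy]methyl}-6-hydroxy-4-methylcyclohex-2-en-1-yl]-6-methylhept-5-en-1-yl acetate
Conditions: Ac2O (1.1 equiv), 2,4,6-collidine, CH2Cl2, −20 °C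
Reagents that add atoms: acetic anhydride, CC(=O)OC(C)=O
Why: Selective acylation, because the primary alcohol reacts far faster than the flanked secondary ring alcohol at low temperature.

Step 9
Reactants: 15 (2S)-2-[(1R,4S,6S)-2-{[(tert-butyldimethylsilyl)oxy]methyl}-6-hydroxy-4-methylcyclohex-2-en-1-yl]-6-methylhept-5-en-1-yl acetate
Product: 16 (2S)-2-[(1R,4S,6S)-6-hydroxy-2-(hydroxymethyl)-4-methylcyclohex-2-en-1-yl]-6-methylhept-5-en-1-yl acetate
Conditions: HF·pyridine, pyridine, THF, 0 °C to rt
Reagents that add atoms: none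
Why: Fluoride-mediated desilylation of the primary silyl ether under buffered conditions that leave the acetate intact.

Step 10
Reactants: 16 (2S)-2-[(1R,4S,6S)-6-hydroxy-2-(hydroxymethyl)-4-methylcyclohex-2-en-1-yl]-6-methylhept-5-en-1-yl acetate
Product: 17 {(3S,5S,6R)-6-[(2S)-1-(acetyloxy)-6-methylhept-5-en-2-yl]-5-hydroxy-3-methylcyclohex-1-en-1-yl}methyl prop-2-ynoate
Conditions: propiolic acid, DCC, DMAP (cat.), CH2Cl2, −20 °C
Reagents that add atoms: propiolic acid, C#CC(=O)O
Why: Steglich carbodiimide esterification at low temperature acylates the primary allylic alcohol in preference to the hindered secondary ring alcohol.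

Step 11
Reactants: 17 {(3S,5S,6R)-6-[(2S)-1-(acetyloxy)-6-methylhept-5-en-2-yl]-5-hydroxy-3-methylcyclohex-1-en-1-yl}methyl prop-2-ynoate
Product: 18 (2S)-2-[(4R,5S,7S,8Z)-5-hydroxy-7-methyl-1-oxo-1,3,4,5,6,7-hexahydrocycloocta[c]furan-4-yl]-6-methylhept-5-en-1-yl acetate
Conditions: (H2IMes)(PCy3)Cl2Ru=CHPh (second-generation Grubbs catalyst, 10 mol %), toluene (2 mM), 80 °C
Reagents that add atoms: none
Why: Proposed new method: a ruthenium alkylidene adds to the terminal ynoate to put the vinyl carbene on the ester-bearing carbon, this carbene ring-closes on the trisubstituted cyclohexene C=C to form the butenolide and thereby opens the six-membered ring to a new alkylidene, which closes on the pendant vinyl group to the Z-configured eight-membered ring, with the alkyne-to-diene conversion as driving force and no stereocentre created or touched; the closest known reaction types are ring-opening/ring-closing enyne metathesis of cycloalkene-ynes with two-carbon ring expansion and the enyne ring-closing metathesis of allyl propiolate to a vinylbutenolide.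

Step 12
Reactants: 18 (2S)-2-[(4R,5S,7S,8Z)-5-hydroxy-7-methyl-1-oxo-1,3,4,5,6,7-hexahydrocycloocta[c]furan-4-yl]-6-methylhept-5-en-1-yl acetate
Product: 19 (2S)-2-[(4R,5S,7S,8R,9R)-5-hydroxy-7-methyl-1-oxo-8,9-methano-1,3,4,5,6,7,8,9-octahydrocycloocta[c]furan-4-yl]-6-methylhept-5-en-1-yl acetate (CNP0267808.2)
Conditions: CH2N2, Pd(OAc)2 (5 mol %), Et2O, 0 °C
Reagents that add atoms: diazomethane, C=[N+]=[N-]
Why: Palladium-catalysed methylene transfer from diazomethane reacts with the cis-disubstituted diene olefin while tri- and tetrasubstituted olefins stay inert, and it occurs on the face anti to the adjacent allylic methyl group, which is also the face of the ring hydroxyl, giving the cis-fused cyclopropane with both new centres R.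

**Compound list**

1 | (E)-but-2-enal (crotonaldehyde) | C/C=C/C=O | starting material
2 | tert-butyl 3-oxobutanoate | CC(=O)CC(=O)OC(C)(C)C | starting material
3 | tert-butyl (3S)-2-acetyl-3-methyl-5-oxopentanoate (both C2 epimers) | CC(=O)C(C(=O)OC(C)(C)C)[C@@H](C)CC=O | intermediate
4 | (5S)-5-methylcyclohex-2-en-1-one | O=C1C[C@@H](C)CC=C1 | intermediate
5 | (1S,4S,6S)-4-methyl-7-oxabicyclo[4.1.0]heptan-2-one | O=C1C[C@@H](C)C[C@@H]2O[C@@H]21 | intermediate
6 | (1S,4S,6S)-4-methyl-7-oxabicyclo[4.1.0]hept-2-en-2-yl trifluoromethanesulfonate | FC(F)(F)S(=O)(=O)OC1=C[C@@H](C)C[C@@H]2O[C@@H]21 | intermediate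
7 | [(1R,4S,6S)-4-methyl-7-oxabicyclo[4.1.0]hept-2-en-2-yl]methanol | OCC1=C[C@@H](C)C[C@@H]2O[C@@H]21 | intermediate
8 | (1R,4S,6S)-4-hydroxy-2-(hydroxymethyl)-6-methylcyclohex-2-en-1-yl acetate | OCC1=C[C@@H](O)C[C@H](C)[C@H]1OC(C)=O | intermediate
9 | O-trimethylsilyl ketene acetal of the bis(O-trimethylsilyl) ether of 8 | C[Si](C)(C)OCC1=C[C@@H](O[Si](C)(C)C)C[C@H](C)[C@H]1OC(=C)O[Si](C)(C)C | intermediate
10 | 2-[(1R,4S,6S)-6-hydroxy-2-(hydroxymethyl)-4-methylcyclohex-2-en-1-yl]acetic acid | OC(=O)C[C@@H]1C(CO)=C[C@@H](C)C[C@@H]1O | intermediate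
11 | (3aR,6S,7aS)-4-(hydroxymethyl)-6-methyl-3a,6,7,7a-tetrahydro-1-benzofuran-2(3H)-one | O=C1C[C@@H]2C(CO)=C[C@@H](C)C[C@@H]2O1 | intermediate
12 | (3S,3aR,6S,7aS)-4-(hydroxymethyl)-6-methyl-3-(4-methylpent-3-en-1-yl)-3a,6,7,7a-tetrahydro-1-benzofuran-2(3H)-one (present as its lithium alkoxide) | O=C1[C@@H](CCC=C(C)C)[C@@H]2C(CO)=C[C@@H](C)C[C@@H]2O1 | intermediate
13 | (3S,3aR,6S,7aS)-4-{[(tert-butyldimethylsilyl)oxy]methyl}-6-methyl-3-(4-methylpent-3-en-1-yl)-3a,6,7,7a-tetrahydro-1-benzofuran-2(3H)-one | O=C1[C@@H](CCC=C(C)C)[C@@H]2C(CO[Si](C)(C)C(C)(C)C)=C[C@@H](C)C[C@@H]2O1 | intermediate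
14 | (1S,2R,5S)-3-{[(tert-butyldimethylsilyl)oxy]methyl}-2-[(2S)-1-hydroxy-6-methylhept-5-en-2-yl]-5-methylcyclohex-3-en-1-ol | OC[C@@H](CCC=C(C)C)[C@@H]1C(CO[Si](C)(C)C(C)(C)C)=C[C@@H](C)C[C@@H]1O | intermediate
15 | (2S)-2-[(1R,4S,6S)-2-{[(tert-butyldimethylsilyl)oxy]methyl}-6-hydroxy-4-methylcyclohex-2-en-1-yl]-6-methylhept-5-en-1-yl acetate | CC(=O)OC[C@@H](CCC=C(C)C)[C@@H]1C(CO[Si](C)(C)C(C)(C)C)=C[C@@H](C)C[C@@H]1O | intermediate
16 | (2S)-2-[(1R,4S,6S)-6-hydroxy-2-(hydroxymethyl)-4-methylcyclohex-2-en-1-yl]-6-methylhept-5-en-1-yl acetate | CC(=O)OC[C@@H](CCC=C(C)C)[C@@H]1C(CO)=C[C@@H](C)C[C@@H]1O | intermediate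
17 | {(3S,5S,6R)-6-[(2S)-1-(acetyloxy)-6-methylhept-5-en-2-yl]-5-hydroxy-3-methylcyclohex-1-en-1-yl}methyl prop-2-ynoate | CC(=O)OC[C@@H](CCC=C(C)C)[C@@H]1C(COC(=O)C#C)=C[C@@H](C)C[C@@H]1O | intermediate
18 | (2S)-2-[(4R,5S,7S,8Z)-5-hydroxy-7-methyl-1-oxo-1,3,4,5,6,7-hexahydrocycloocta[c]furan-4-yl]-6-methylhept-5-en-1-yl acetate | CC(=O)OC[C@@H](CCC=C(C)C)[C@@H]1C2=C(C(=O)OC2)/C=C\[C@@H](C)C[C@@H]1O | intermediate
19 | (2S)-2-[(4R,5S,7S,8R,9R)-5-hydroxy-7-methyl-1-oxo-8,9-methano-1,3,4,5,6,7,8,9-octahydrocycloocta[c]furan-4-yl]-6-methylhept-5-en-1-yl acetate (CNP0267808.2) | CC(=O)OC[C@@H](CCC=C(C)C)[C@@H]1C2=C(C(=O)OC2)[C@@H]2C[C@@H]2[C@@H](C)C[C@@H]1O | target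

**Totals**

Total step count: 12. Longest linear sequence: 12 steps (from 1 and 2 to 19).

**Steps most likely to fail, with fallbacks**

Step 11 (ring-expanding enyne metathesis). The carbene must engage an unstrained trisubstituted ring olefin, form a tetrasubstituted butenolide olefin and then close an eight-membered ring; stalling after alkyne insertion or oligomerisation is possible. The fallback sets out from 17 and comes back at 18, doing the same bond reorganisation stepwise without a carbene. EtAlCl2 (2.5 equiv, CH2Cl2, −40 °C) promotes intramolecular [2+2] cycloaddition of the ynoate onto the ring olefin to give the cyclobutene-fused tricyclic lactone F5. Thermolysis (o-xylene, 200 °C, sealed tube) then opens the cyclobutene by 4π-electrocyclic ring opening, and the strained diene first formed relaxes to the Z-configured diene 18. The two new ring-fusion centres of F5 are lost again, so their configuration does not matter.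

Step 4 (Stille coupling in the presence of an oxirane that becomes a vinyl oxirane). Zerovalent palladium may ionise the oxirane before or after coupling, and acetate may also attack the proximal terminus; 8 should be used at once to avoid acetyl migration. The fallback sets out from 5 and comes back at 11, moving the cross-coupling behind the rearrangement so that palladium meets the vinyl oxirane only together with acetic acid:
- tBuMe2SiOTf/Et3N converts 5 into the silyl enol ether tert-butyldimethyl{[(1S,4S,6S)-4-methyl-7-oxabicyclo[4.1.0]hept-2-en-2-yl]oxy}silane F1.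
- Pd(PPh3)4/AcOH at rt gives the syn-1,4-adduct (1R,4S,6S)-2-[(tert-butyldimethylsilyl)oxy]-4-hydroxy-6-methylcyclohex-2-en-1-yl acetate F2.
- Ireland–Claisen rearrangement (Me3SiCl, LiN(iPr)2, then 1 M HCl) gives the keto lactone (3aS,6S,7aS)-6-methylhexahydro-1-benzofuran-2,4-dione F3.
- Kinetic enolisation at the CH2 side (KN(SiMe3)2, PhNTf2, −78 °C) gives (3aS,6S,7aS)-6-methyl-2-oxo-2,3,3a,6,7,7a-hexahydro-1-benzofuran-4-yl trifluoromethanesulfonate F4.
- Stille coupling with Bu3SnCH2OH (Pd(PPh3)4, LiCl) delivers 11.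

Step 12 (cyclopropanation). The diene olefin is conjugated to an electron-poor butenolide and may react slowly, and the facial preference rests on the allylic methyl group alone. The fallback sets out from 18 and comes back at 19, replacing intermolecular palladium-carbene transfer by hydroxyl-directed zinc carbenoid delivery. The ring hydroxyl of 18 is converted into its zinc alkoxide with Et2Zn and treated with CH2I2 (CH2Cl2, −20 °C, 1.5 equiv of carbenoid). Intramolecular delivery syn to the hydroxyl puts the methylene on the same face and speeds this olefin up relative to the remote trisubstituted side-chain olefin. No new compound is formed on the way.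

**Further compounds**

F1 | step 4 | tert-butyldimethyl{[(1S,4S,6S)-4-methyl-7-oxabicyclo[4.1.0]hept-2-en-2-yl]oxy}silane | CC(C)(C)[Si](C)(C)OC1=C[C@@H](C)C[C@@H]2O[C@@H]21
F2 | step 4 | (1R,4S,6S)-2-[(tert-butyldimethylsilyl)oxy]-4-hydroxy-6-methylcyclohex-2-en-1-yl acetate | CC(C)(C)[Si](C)(C)OC1=C[C@@H](O)C[C@H](C)[C@H]1OC(C)=O
F3 | step 4 | (3aS,6S,7aS)-6-methylhexahydro-1-benzofuran-2,4-dione | O=C1C[C@@H]2C(=O)C[C@@H](C)C[C@@H]2O1
F4 | step 4 | (3aS,6S,7aS)-6-methyl-2-oxo-2,3,3a,6,7,7a-hexahydro-1-benzofuran-4-yl trifluoromethanesulfonate | O=C1C[C@@H]2C(OS(=O)(=O)C(F)(F)F)=C[C@@H](C)C[C@@H]2O1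
F5 | step 11 | cyclobutene-fused tricyclic lactone from intramolecular [2+2] cycloaddition of 17 (either cis ring-fusion isomer at the two new centres) | CC(=O)OC[C@@H](CCC=C(C)C)[C@@H]1C23COC(=O)C2=CC3[C@@H](C)C[C@@H]1O
F0 | step 12 | none | none
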